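(Its constants are made up.)

Answer the 3 questions below for this flask, and keep an eye on the reagent while the run goes.

solid substrate 0.50 mM; reagent 0.500 equiv (fed, over 3.0 s); free catalyst 1 mol%; time 2.0 min

    starting material + catalyst intermediate A ⇌ catalyst intermediate B (K1 = 21000 /M, k1 = 3.3 × 10⁵ /M/s)
    catalyst intermediate B ⇌ free catalyst + product (K2 = 2.9 × 10⁻⁴ M, k2 = 23 /s)
    reagent + free catalyst → catalyst intermediate A (k3 = 2.4 × 10⁶ /M/s)
    starting material + product ⇌ idle adduct, settled at all times (K4 = 2500 /M)
    solid substrate ⇌ starting material, rate k5*(cs5 - [starting material]) while solid is left; crystals form when [starting material] > cs5 (cs5 = 0.017 mM, k5 = 5.9 /s)

- percentages count the solid substrate that a species holds: one idle adduct counts as two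
- product is meant together with its idle adduct
- solid, in amounts per volume of the solution: solid substrate
- at the start none of the solid substrate is in solution
- what has only dissolved of solid substrate counts as not reacted
- in an amount of product, one idle adduct counts as one product
- the reaction counts as stopped when no species that holds the solid substrate changes by six tenths of a point or more over the second half of the time
- starting material means what is dissolved; the solid is not counted in it
- run time (flask): 2.0 min

* the state of affairs at 2.0 min: stopped, and by what, or still going (for what has run out or reacted, a solid counts together with what of it has only dissolved) (it is still moving / all of the solid substrate has reacted / no working catalyst is left / forward and back rates have come level / the reagent has run out first)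
* the product standing at 2.0 min, as a percentage of the solid substrate charged
* the starting material standing at 2.0 min, as a percentage of the solid substrate charged

Follow one reagent molecule. It turns free catalyst into catalyst intermediate A, which takes up starting material to become catalyst intermediate B, and that releases one product. One reagent therefore pays for one product, so the charges allow 50.0%, and the reagent is the limiting reagent, since its charge is smaller than that of the solid substrate.

Now ask how long this takes. Dissolving has a half-life of 0.117 s, far shorter than the run, so for this estimate hold the starting material near its solubility, 0.017 mM. Intermediate A then moves on at a pseudo-first-order 5.61 /s. At the fork, intermediate B goes forward at 23 /s or back at 15.7 /s, a forward chance of 59.4%. With the catalyst resting as intermediate A, the flask turns over at about 0.0167 mM/s, so the reagent charge lasts about 15.0 s, far shorter than the run. Expect the reagent to finish first, with solid still present and starting material at 3.40% of the charge.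

The weak link is the ceiling: spent reagent may still sit on the catalyst, as intermediate A or B, and not yet stand as product. Reforge it with balances at rest. Step 1 gives intermediate B over intermediate A as 0.357. Free product is about 0.240 mM, so free catalyst over intermediate B is 1.21. Call h the held share, the fraction of the catalyst standing as intermediate A or B once the reagent has finished: 75.9%. Subtract the loading times h from the ceiling, and commit to 49.2% of product.

The forecast says the reagent has run out first, with 49.2% of product and 3.4% of starting material, reasoning “capping product near 50% less the little held on the catalyst”. My hand figures give the same three answers.

The flask gives the reagent has run out first, 49.2% and 3.40%, with 0% of its reagent left. A neighbour flask with 2.00 equiv of reagent ends differently: solid substrate goes first, and 50% of its reagent remains. In this flask, intermediates A and B stand at 55.7% and 19.9% of the catalyst charged, against a reckoned h of 75.9%. For the neighbour with 0.20 mM of solid substrate, reckon free product at about 0.0959 mM, lower than the reckoning here, so h comes to 55.7%, lower as well; of its catalyst charged, that neighbour shows intermediates A and B at 40.8% and 14.6%.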